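The six-membered carbocycle is numbered from the quaternary oxirane carbon (C1, bearing C7) through the benzoyloxy carbon C2, carbinol C3 and alkene C4=C5 to the oxirane CH C6. Seen this way, the target is a disguised benzoate. The exocyclic C1–C7 bond, the oxygen on C2 and on C3, and sp2 character at C1/C6 and C4/C5 are all encoded in methyl benzoate once its ortho,meta bond is oxygenated. Whole-cell toluene dioxygenase makes both C–O bonds and two stereocentres in one operation on unmodified commercial methyl benzoate 1. It gives cis-dienediol 2 as one enantiomer, with C2 already correct. Singlet oxygen addition anti to both oxygens, phosphine deoxygenation to the C1–C6 oxirane and one Mitsunobu inversion at C3 complete the route.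

Key step: step 1

Remark: these atom labels are kept for every intermediate. The two reducing equivalents consumed in step 1 come from cellular NADH, which the cells regenerate from glucose.

Step 1
Reactants: 1 methyl benzoate
Product: 2 methyl (5S,6R)-5,6-dihydroxycyclohexa-1,3-diene-1-carboxylate (cis-diol; C2 is R, C3 is S)
Conditions: E. coli JM109(pDTG601) whole cells (toluene dioxygenase, IPTG-induced), air sparge, glucose feed, mineral medium pH 7, 30–35 °C; EtOAc extraction
Reagents that add atoms: dioxygen, O=O
Why: Electrons from NADH pass through the reductase, the ferredoxin and the [2Fe–2S] cluster to the mononuclear non-heme iron centre of the oxygenase, where bound O2 is delivered as one unit to a single face of the C2–C3 bond, so both new C–O bonds are cis. The closest known reaction type is the toluene dioxygenase cis-dihydroxylation of toluene, halobenzenes and benzoate esters, and because the host lacks the diol dehydrogenase, 2 should accumulate instead of being oxidised on to a catechol. No ring is closed; the aromatic ring is converted into the C1=C6/C4=C5 diene with C7 already attached. The configurations at C2 and C3 are fixed by the chiral active-site pocket, which docks the ring substituent as it docks the methyl group of toluene and exposes only one arene face to iron. The step needs ortho,meta attack rather than ipso,ortho or meta,para attack, plus absolute facial selectivity; both follow from that binding mode, and the small neutral methyl ester is chosen because it should fit the pocket best. The electron-poor ester should also slow acid-induced dehydration of 2 to a phenol during extraction.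

Step 2
Reactants: 2 methyl (5S,6R)-5,6-dihydroxycyclohexa-1,3-diene-1-carboxylate
Product: 3 methyl (5S,6R)-5-[(tert-butyldimethylsilyl)oxy]-6-hydroxycyclohexa-1,3-diene-1-carboxylate (C3 silyl ether, C2 hydroxyl free)
Conditions: TBSCl (1.05 equiv), imidazole, DMF, −10 → 0 °C
Reagents that add atoms: tert-butyldimethylsilyl chloride, CC(C)(C)[Si](C)(C)Cl
Why: Silyl ether formation with TBSCl/imidazole should select the C3 hydroxyl because it is remote from the C1 ester, whereas the C2 hydroxyl is flanked by the substituted sp2 carbon and hydrogen-bonded to the ester carbonyl, the same distal preference that is well established for arene cis-dihydrodiols, and no stereocentre is touched.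

Step 3
Reactants: 3 methyl (5S,6R)-5-[(tert-butyldimethylsilyl)oxy]-6-hydroxycyclohexa-1,3-diene-1-carboxylate
Product: 4 (1R,6S)-6-[(tert-butyldimethylsilyl)oxy]-2-(hydroxymethyl)cyclohexa-2,4-dien-1-ol
Conditions: iBu2AlH (3.3 equiv), CH2Cl2, −78 → −40 °C; aq potassium sodium tartrate
Reagents that add atoms: none
Why: Hydride 1,2-reduction of a conjugated ester by iBu2AlH at low temperature should stop at the allylic alcohol without touching the diene or the silyl ether, the first equivalent being consumed by the free C2 hydroxyl, and the non-acidic tartrate work-up avoids dehydrative rearomatisation.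

Step 4
Reactants: 4 (1R,6S)-6-[(tert-butyldimethylsilyl)oxy]-2-(hydroxymethyl)cyclohexa-2,4-dien-1-ol; 5 benzoyl chloride
Product: 6 [(5S,6R)-6-(benzoyloxy)-5-[(tert-butyldimethylsilyl)oxy]cyclohexa-1,3-dien-1-yl]methyl benzoate
Conditions: BzCl (2.5 equiv), pyridine, 4-(dimethylamino)pyridine (cat.), CH2Cl2, 0 °C → rt
Reagents that add atoms: benzoyl chloride, O=C(Cl)c1ccccc1
Why: Nucleophile-catalysed acylation with an acid chloride esterifies the primary C7 and the secondary C2 hydroxyl in one operation with retention at C2 while C3 stays masked, and the basic medium keeps the acid-sensitive diene intact.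

Step 5
Reactants: 6 [(5S,6R)-6-(benzoyloxy)-5-[(tert-butyldimethylsilyl)oxy]cyclohexa-1,3-dien-1-yl]methyl benzoate
Product: 8 [(1S,2S,3S,6S)-2-(benzoyloxy)-3-[(tert-butyldimethylsilyl)oxy]-7-oxabicyclo[4.1.0]hept-4-en-1-yl]methyl benzoate (oxirane anti to both the C2 and the C3 oxygen), via endoperoxide 7 (not isolated)
Conditions: O2, 5,10,15,20-tetraphenylporphyrin (cat.), visible light, CH2Cl2, −30 °C; Ar purge, dark, PPh3 (1.05 equiv), −30 °C → rt
Reagents that add atoms: dioxygen, O=O
Why: Sensitised photooxygenation gives a singlet-oxygen [4+2] cycloaddition across C1 and C4 of the s-cis diene on the face opposite the C2 benzoate and C3 silyl ether, which sets C1, and the known phosphine deoxygenation of unsaturated bicyclic endoperoxides follows, with PPh3 attacking the less hindered oxygen on secondary C4 so that the C1 alkoxide closes on C6 in a syn SN2′ displacement of Ph3P=O, which sets C6 on the same face and moves the alkene to C4=C5.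

Step 6
Reactants: 8 [(1S,2S,3S,6S)-2-(benzoyloxy)-3-[(tert-butyldimethylsilyl)oxy]-7-oxabicyclo[4.1.0]hept-4-en-1-yl]methyl benzoate
Product: 9 [(1S,2S,3S,6S)-2-(benzoyloxy)-3-hydroxy-7-oxabicyclo[4.1.0]hept-4-en-1-yl]methyl benzoate (C3 epimer of the target; hydroxyl cis to the C2 benzoate)
Conditions: Bu4NF/AcOH (1:1, 1.5 equiv), THF, 0 °C
Reagents that add atoms: none
Why: Fluoride-mediated desilylation is driven by the strong Si–F bond, and the acetic acid buffer protonates the C3 alkoxide as it forms, so that benzoyl migration from the cis C2 oxygen and attack on the vinyl oxirane should be suppressed while C3 keeps its configuration.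

Step 7
Reactants: 9 [(1S,2S,3S,6S)-2-(benzoyloxy)-3-hydroxy-7-oxabicyclo[4.1.0]hept-4-en-1-yl]methyl benzoate
Product: 10 [(1S,2S,3R,6S)-2-(benzoyloxy)-3-(formyloxy)-7-oxabicyclo[4.1.0]hept-4-en-1-yl]methyl benzoate
Conditions: PPh3, DIAD, THF, 0 °C; then 9 and HCO2H, 0 °C → rt
Reagents that add atoms: formic acid, O=CO
Why: In this Mitsunobu reaction the C3 hydroxyl is activated as its oxyphosphonium ion and displaced by formate in an SN2 process from the oxirane-side face, which inverts C3 to the R configuration of the target, the C2 benzoate being cis to the leaving group and so unable to participate, and the acid being taken up by the preformed betaine so that the oxirane meets little free acid.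

Step 8
Reactants: 10 [(1S,2S,3R,6S)-2-(benzoyloxy)-3-(formyloxy)-7-oxabicyclo[4.1.0]hept-4-en-1-yl]methyl benzoate
Product: 11 [(1S,2S,3R,6S)-2-(benzoyloxy)-3-hydroxy-7-oxabicyclo[4.1.0]hept-4-en-1-yl]methyl benzoate (target)
Conditions: KHCO3 (0.2 equiv), MeOH, 0 °C
Reagents that add atoms: none
Why: Base-catalysed transesterification discriminates on rate, since an unhindered formate is far more electrophilic than a conjugated benzoate, so brief exposure to KHCO3 in cold methanol should free the C3 hydroxyl with retention (acyl–oxygen cleavage) while both benzoates and the oxirane survive.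

Compound list
1 | methyl benzoate | COC(=O)c1ccccc1 | starting material
2 | methyl (5S,6R)-5,6-dihydroxycyclohexa-1,3-diene-1-carboxylate | COC(=O)C1=CC=C[C@H](O)[C@@H]1O | intermediate
3 | methyl (5S,6R)-5-[(tert-butyldimethylsilyl)oxy]-6-hydroxycyclohexa-1,3-diene-1-carboxylate | COC(=O)C1=CC=C[C@H](O[Si](C)(C)C(C)(C)C)[C@@H]1O | intermediate
4 | (1R,6S)-6-[(tert-butyldimethylsilyl)oxy]-2-(hydroxymethyl)cyclohexa-2,4-dien-1-ol | OCC1=CC=C[C@H](O[Si](C)(C)C(C)(C)C)[C@@H]1O | intermediate
5 | benzoyl chloride | O=C(Cl)c1ccccc1 | starting material
6 | [(5S,6R)-6-(benzoyloxy)-5-[(tert-butyldimethylsilyl)oxy]cyclohexa-1,3-dien-1-yl]methyl benzoate | O=C(OCC1=CC=C[C@H](O[Si](C)(C)C(C)(C)C)[C@@H]1OC(=O)c1ccccc1)c1ccccc1 | intermediate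
7 | [(1R,4R,7S,8R)-7-(benzoyloxy)-8-[(tert-butyldimethylsilyl)oxy]-2,3-dioxabicyclo[2.2.2]oct-5-en-1-yl]methyl benzoate (peroxide bridge anti to both oxygens) | O=C(OC[C@]12OO[C@H](C=C1)[C@H](O[Si](C)(C)C(C)(C)C)[C@@H]2OC(=O)c1ccccc1)c1ccccc1 | intermediate
8 | [(1S,2S,3S,6S)-2-(benzoyloxy)-3-[(tert-butyldimethylsilyl)oxy]-7-oxabicyclo[4.1.0]hept-4-en-1-yl]methyl benzoate | O=C(OC[C@]12O[C@H]1C=C[C@H](O[Si](C)(C)C(C)(C)C)[C@@H]2OC(=O)c1ccccc1)c1ccccc1 | intermediate
9 | [(1S,2S,3S,6S)-2-(benzoyloxy)-3-hydroxy-7-oxabicyclo[4.1.0]hept-4-en-1-yl]methyl benzoate | O=C(OC[C@]12O[C@H]1C=C[C@H](O)[C@@H]2OC(=O)c1ccccc1)c1ccccc1 | intermediate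
10 | [(1S,2S,3R,6S)-2-(benzoyloxy)-3-(formyloxy)-7-oxabicyclo[4.1.0]hept-4-en-1-yl]methyl benzoate | O=C(OC[C@]12O[C@H]1C=C[C@@H](OC=O)[C@@H]2OC(=O)c1ccccc1)c1ccccc1 | intermediate
11 | [(1S,2S,3R,6S)-2-(benzoyloxy)-3-hydroxy-7-oxabicyclo[4.1.0]hept-4-en-1-yl]methyl benzoate | O=C(OC[C@]12O[C@H]1C=C[C@@H](O)[C@@H]2OC(=O)c1ccccc1)c1ccccc1 | target

Total step count: 8
Longest linear sequence: 8 steps (1 → 11)

Steps most likely to fail

Step 7 (Mitsunobu inversion). Three things may go wrong:
- The activated allylic C3–O bond may be captured with allylic transposition at C5.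
- It may ionise partly, which would erode the inversion.
- The vinyl oxirane may be opened by the carboxylic acid.

The fallback replaces redox condensation by sulfonate displacement with an oxygen nucleophile that releases the alcohol directly. It sets out from 9. MsCl and Et3N in CH2Cl2 at −20 °C give the C3 mesylate F1. KNO2 in DMSO at rt displaces it through oxygen with inversion to give the C3 nitrite ester F2. This ester hydrolyses on aqueous work-up. The route is rejoined at 11, so 10 and step 8 are bypassed.

Step 5 (photooxygenation and deoxygenation). Four things may go wrong: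
- The phosphine may attack the more hindered peroxide oxygen.
- The tertiary C1–O bond may break first, placing the oxirane on the wrong alkene.
- An ene reaction at the C7 hydrogens may compete with the cycloaddition.
- The peroxide may isomerise in a Kornblum–DeLaMare manner.

The fallback abandons the peroxide altogether. It sets out from 6, which is epoxidised directly with 3-chloroperoxybenzoic acid in Na2HPO4-buffered CH2Cl2 at 0 °C. The trisubstituted C1=C6 alkene is the more nucleophilic one, and approach should occur anti to the C2 benzoate. The route is rejoined at 8. This detour creates no new compound (F0).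

Step 6 (desilylation). Two things may go wrong:
- The benzoyl group may shift from the C2 oxygen to the neighbouring cis C3 alkoxide.
- The vinyl oxirane may be opened by fluoride or acetic acid.

The fallback moves the deprotection ahead of oxirane formation. It sets out from 7, which is now isolated by cold chromatography. HF·pyridine in THF/pyridine at 0 °C is acidic, so no alkoxide forms and no base-induced peroxide fragmentation occurs. It gives the C3 hydroxy endoperoxide F3. PPh3 in CH2Cl2 then effects the same syn SN2′ deoxygenation, and the route is rejoined at 9.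

Further compounds
F1 | step 7 | [(1S,2S,3S,6S)-2-(benzoyloxy)-3-(methanesulfonyloxy)-7-oxabicyclo[4.1.0]hept-4-en-1-yl]methyl benzoate | O=C(OC[C@]12O[C@H]1C=C[C@H](OS(C)(=O)=O)[C@@H]2OC(=O)c1ccccc1)c1ccccc1
F2 | step 7 | [(1S,2S,3R,6S)-2-(benzoyloxy)-3-(nitrosooxy)-7-oxabicyclo[4.1.0]hept-4-en-1-yl]methyl benzoate | O=C(OC[C@]12O[C@H]1C=C[C@@H](ON=O)[C@@H]2OC(=O)c1ccccc1)c1ccccc1
F0 | step 5 | none | none
F3 | step 6 | [(1R,4R,7S,8R)-7-(benzoyloxy)-8-hydroxy-2,3-dioxabicyclo[2.2.2]oct-5-en-1-yl]methyl benzoate | O=C(OC[C@]12OO[C@H](C=C1)[C@H](O)[C@@H]2OC(=O)c1ccccc1)c1ccccc1
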